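## Retrosynthetic overview

1. Lutein dimyristate ⇒ lutein + myristoyl chloride; lutein ⇒ Wittig union at C11'=C12' of a β-half C25 phosphonium salt with an ε-ring C15 dienal; the C25 unit ⇒ Wittig union at C11=C12 of a β-ring C15 phosphonium salt with 2,7-dimethylocta-2,4,6-trienedial.
2. β-ring C15 salt ⇒ (4R)-4-hydroxy-β-cyclocitral ⇒ a chlorocyclohexane in which the ring bonds C2–C3 and C1–C6 are cut together, leaving isobutylene and an open-chain chiral acetal that carries the C5=C6 olefin.
3. Enabling feature: in the β-ring the gem-dimethyl carbon C1 and the methylene C2 are an isobutylene unit lodged between the carbinol carbon C3 (an aldehyde carbon, 1,3 to C1) and the olefinic carbon C6 (C5=C6 lies 1,5 to C1, as in an open carotenoid end group). A Prins addition at C3 therefore creates exactly the C1 cation with which a carotenoid cyclase closes this ring.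
4. The ε-ring is not built: it comes from (R)-α-ionone, and its C3' oxygen is added by allylic oxidation and catalyst-controlled reduction.
5. Ring order: only the β-ring is formed (step 4); both rings are complete before the polyene is assembled (steps 15 and 18).

Key step: step 4

Atom numbers in the text (C1–C7, primed for the ε-half) follow carotenoid numbering.

Assumption: (R)-(+)-α-ionone of high enantiomeric purity is taken as purchasable; the olefin geometry of 7 and the configurations at C5 and C6 of 13–16 are deliberately left uncontrolled, because both carbons become sp2 in step 7.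

## Route

**Step 1**
Reactants: 1 2-methylallylmagnesium chloride; 2 triethyl orthoformate
Product: 3 4,4-diethoxy-2-methylbut-1-ene
Conditions: THF/toluene, 0 °C to 80 °C; aq. NH4Cl
Reagents that add atoms: triethyl orthoformate (2), CCOC(OCC)OCC
Why: Bodroux–Chichibabin reaction, in which the allylic Grignard reagent displaces one ethoxide of the orthoester and so delivers the β,γ-unsaturated aldehyde directly as its acetal, avoiding the free aldehyde that would slip into conjugation.

**Step 2**
Reactants: 3 4,4-diethoxy-2-methylbut-1-ene; 4 (2R,4R)-pentane-2,4-diol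
Product: 5 (4R,6R)-4,6-dimethyl-2-(2-methylprop-2-en-1-yl)-1,3-dioxane
Conditions: pyridinium p-toluenesulfonate (cat.), toluene, 50 °C, ethanol removed under reduced pressure
Reagents that add atoms: (2R,4R)-pentane-2,4-diol (4), C[C@@H](O)C[C@@H](C)O
Why: acid-catalysed transacetalisation driven by removal of ethanol; because the diol is C2-symmetric the acetal carbon is not stereogenic and a single dioxane should result.

**Step 3**
Reactants: 5 (4R,6R)-4,6-dimethyl-2-(2-methylprop-2-en-1-yl)-1,3-dioxane; 6 (Z)-but-2-ene-1,4-diyl diacetate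
Product: 7 4-[(4R,6R)-4,6-dimethyl-1,3-dioxan-2-yl]-3-methylbut-2-en-1-yl acetate
Conditions: 6 (3 equiv), second-generation Hoveyda–Grubbs catalyst RuCl2(H2IMes)(=CH-C6H4-2-OiPr) (5 mol%), CH2Cl2, 40 °C
Reagents that add atoms: (Z)-but-2-ene-1,4-diyl diacetate (6), CC(=O)OC/C=C\COC(C)=O
Why: olefin cross-metathesis of a 1,1-disubstituted alkene with an allylic acetate partner is an established way to prenyl-type acetates; an E-major E/Z mixture is expected and is acceptable here.

**Step 4**
Reactants: 7 4-[(4R,6R)-4,6-dimethyl-1,3-dioxan-2-yl]-3-methylbut-2-en-1-yl acetate; 8 isobutylene; 9 titanium tetrachloride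
Product: 13 [(4S)-2-chloro-4-{[(2R,4R)-4-hydroxypentan-2-yl]oxy}-2,6,6-trimethylcyclohexyl]methyl acetate, via oxocarbenium titanate 10 (not isolated), via tertiary C1 cation 11 (not isolated), via cyclohexyl C5 cation 12 (not isolated)
Conditions: 8 (3 equiv), TiCl4 (2.2 equiv), CH2Cl2, −78 °C, 30 min; sat. aq. NaHCO3 at −78 °C
Reagents that add atoms: isobutylene (8), CC(C)=C; titanium tetrachloride (9), Cl[Ti](Cl)(Cl)Cl
Why: Proposed new method: TiCl4 ionises the dioxane at the C–O bond next to the axial methyl group, and isobutylene attacks the oxocarbenium carbon C3 with its CH2 terminus anti to the departing oxygen (Prins addition, C2–C3); this creates the tertiary C1 cation 11, which is captured by the C5=C6 olefin in a 6-endo-trig, chair-like cation–olefin closure (C1–C6) to give the tertiary C5 cation 12, which collapses with chloride. The closest known reaction types are the chiral 2,4-pentanediol-acetal-initiated cation–olefin cyclisation, the Lewis acid Prins addition of acetals to 1,1-disubstituted alkenes and the acid cyclisation of pseudoionone to ionones; what is new is that an external alkene is inserted between initiator and terminator, a formal [4+2] annulation. The one stereocentre that matters, C3, is set by the (4R,6R)-dioxane template through invertive opening, which should place O, C2 and C4 as in the target; C5 and C6 are formed without control and are erased in step 7. The step needs isobutylene to win over the internal olefin at the oxocarbenium stage, which is secured because the internal olefin could only close a three- or four-membered ring onto C3 and is deactivated by the Lewis acid-bound acetate; it also needs ring closure to outrun addition of a second isobutylene, which is secured by the six-membered transition state and a small excess of isobutylene at −78 °C. Any olefinic termination products should re-add HCl in the TiCl4/HCl medium to the same tertiary chloride, so that one constitution results.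

**Step 5**
Reactants: 13 [(4S)-2-chloro-4-{[(2R,4R)-4-hydroxypentan-2-yl]oxy}-2,6,6-trimethylcyclohexyl]methyl acetate
Product: 14 [(4S)-2-chloro-2,6,6-trimethyl-4-{[(2R)-4-oxopentan-2-yl]oxy}cyclohexyl]methyl acetate
Conditions: Dess–Martin periodinane (1.3 equiv), CH2Cl2, 0 °C to rt
Reagents that add atoms: none
Why: Dess–Martin oxidation of the only free hydroxyl under neutral conditions, which spare the tertiary chloride and the acetate and turn the auxiliary into a β-alkoxy ketone ready for elimination.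

**Step 6**
Reactants: 14 [(4S)-2-chloro-2,6,6-trimethyl-4-{[(2R)-4-oxopentan-2-yl]oxy}cyclohexyl]methyl acetate
Product: 15 (1S)-3-chloro-4-(hydroxymethyl)-3,5,5-trimethylcyclohexan-1-ol
Conditions: K2CO3 (0.3 equiv), MeOH, 0 °C to rt, short reaction time
Reagents that add atoms: none
Why: retro-oxa-Michael (E1cB) cleavage of the β-alkoxy ketone releases the C3 hydroxyl without touching its configuration, with concurrent methanolysis of the acetate; the tertiary chloride is expected to survive brief exposure to cold methanolic carbonate.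

**Step 7**
Reactants: 15 (1S)-3-chloro-4-(hydroxymethyl)-3,5,5-trimethylcyclohexan-1-ol
Product: 17 (4R)-4-hydroxy-2,6,6-trimethylcyclohex-1-ene-1-carbaldehyde, via chloro aldehyde 16 (not isolated)
Conditions: TEMPO (10 mol%), PhI(OAc)2 (1.1 equiv), CH2Cl2, rt; then Et3N (3 equiv), 0 °C to rt
Reagents that add atoms: none
Why: oxoammonium (TEMPO) oxidation takes primary in preference to secondary alcohols, and the resulting β-chloro aldehyde loses HCl by E1cB on addition of Et3N, which places the double bond specifically between C5 and C6 and removes both uncontrolled centres.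

**Step 8**
Reactants: 17 (4R)-4-hydroxy-2,6,6-trimethylcyclohex-1-ene-1-carbaldehyde; 18 ethyl (2E)-4-(diethoxyphosphoryl)-3-methylbut-2-enoate
Product: 20 ethyl (2E,4E)-5-[(4R)-4-hydroxy-2,6,6-trimethylcyclohex-1-en-1-yl]-3-methylpenta-2,4-dienoate, via sodium phosphonate carbanion 19 (not isolated)
Conditions: 18 (1.5 equiv), NaH (1.4 equiv), THF, 0 °C; then 17, 0 °C to rt; the 2E isomer is separated by chromatography
Reagents that add atoms: ethyl (2E)-4-(diethoxyphosphoryl)-3-methylbut-2-enoate (18), CCOC(=O)/C=C(C)/CP(=O)(OCC)OCC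
Why: vinylogous Horner–Wadsworth–Emmons olefination of the kind used on β-cyclocitral, E-selective at the new C7=C8 bond; the free hydroxyl is tolerated because the stabilised carbanion is too weak a base to deprotonate it.

**Step 9**
Reactants: 20 ethyl (2E,4E)-5-[(4R)-4-hydroxy-2,6,6-trimethylcyclohex-1-en-1-yl]-3-methylpenta-2,4-dienoate
Product: 21 (2E,4E)-5-[(4R)-4-hydroxy-2,6,6-trimethylcyclohex-1-en-1-yl]-3-methylpenta-2,4-dien-1-ol
Conditions: i-Bu2AlH (3.5 equiv), CH2Cl2, −78 °C; aq. Rochelle salt
Reagents that add atoms: none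
Why: 1,2-reduction of the conjugated ester to the allylic alcohol by i-Bu2AlH, which leaves the polyene untouched.

**Step 10**
Reactants: 21 (2E,4E)-5-[(4R)-4-hydroxy-2,6,6-trimethylcyclohex-1-en-1-yl]-3-methylpenta-2,4-dien-1-ol; 22 triphenylphosphine hydrobromide
Product: 23 {(2E,4E)-5-[(4R)-4-hydroxy-2,6,6-trimethylcyclohex-1-en-1-yl]-3-methylpenta-2,4-dien-1-yl}triphenylphosphonium bromide
Conditions: 22 (1.05 equiv), MeOH, rt, dark
Reagents that add atoms: triphenylphosphine hydrobromide (22), [Br-].c1ccc(cc1)[PH+](c1ccccc1)c1ccccc1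
Why: acid-mediated SN1-type substitution of the pentadienylic alcohol by triphenylphosphine at the primary terminus, the standard entry to C15 Wittig salts; the non-allylic ring hydroxyl is inert.

**Step 11**
Reactants: 24 (R)-α-ionone; 25 diethyl (cyanomethyl)phosphonate
Product: 27 (2E,4E)-3-methyl-5-[(1R)-2,6,6-trimethylcyclohex-2-en-1-yl]penta-2,4-dienenitrile, via sodium cyanomethylphosphonate carbanion 26 (not isolated)
Conditions: 25 (1.3 equiv), NaH (1.25 equiv), THF, 0 °C to rt; the 2E isomer is separated by chromatography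
Reagents that add atoms: diethyl (cyanomethyl)phosphonate (25), CCOP(=O)(CC#N)OCC
Why: Horner–Wadsworth–Emmons olefination of the methyl ketone, E-major at the new trisubstituted bond; the stabilised carbanion is too weakly basic to epimerise C6'.

**Step 12**
Reactants: 27 (2E,4E)-3-methyl-5-[(1R)-2,6,6-trimethylcyclohex-2-en-1-yl]penta-2,4-dienenitrile; 28 tert-butyl hydroperoxide
Product: 29 (2E,4E)-3-methyl-5-[(1R)-2,6,6-trimethyl-4-oxocyclohex-2-en-1-yl]penta-2,4-dienenitrile
Conditions: 28 (70% in water, 6 equiv), CuI (5 mol%), MeCN, 50 °C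
Reagents that add atoms: tert-butyl hydroperoxide (28), CC(C)(C)OO
Why: copper-catalysed Kharasch-type allylic oxidation at the ring allylic methylene, as known for α-ionone going to 3-oxo-α-ionone; the shielded C6' hydrogen is spared and the neutral medium should keep that centre intact.

**Step 13**
Reactants: 29 (2E,4E)-3-methyl-5-[(1R)-2,6,6-trimethyl-4-oxocyclohex-2-en-1-yl]penta-2,4-dienenitrile
Product: 30 (2E,4E)-5-[(1R,4R)-4-hydroxy-2,6,6-trimethylcyclohex-2-en-1-yl]-3-methylpenta-2,4-dienenitrile
Conditions: (S)-2-methyl-CBS-oxazaborolidine (20 mol%), catecholborane (1.5 equiv), toluene, −78 °C; aq. NaHCO3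
Reagents that add atoms: none
Why: Corey–Bakshi–Shibata reduction in which the alkenyl side of the enone acts as the large group, so that the (S)-catalyst should give the (4R) carbinol; this is also the face the substrate itself should favour (hydride anti to the axial methyl of the gem-dimethyl group), giving the 3',6'-trans relationship of lutein.

**Step 14**
Reactants: 30 (2E,4E)-5-[(1R,4R)-4-hydroxy-2,6,6-trimethylcyclohex-2-en-1-yl]-3-methylpenta-2,4-dienenitrile
Product: 32 (2E,4E)-5-[(1R,4R)-4-hydroxy-2,6,6-trimethylcyclohex-2-en-1-yl]-3-methylpenta-2,4-dienal, via aluminium aldimine 31 (not isolated)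
Conditions: i-Bu2AlH (2.5 equiv), CH2Cl2, −78 °C; aq. Rochelle salt buffered at pH 7, 0 °C
Reagents that add atoms: water, O
Why: partial reduction of the nitrile by i-Bu2AlH to the N-aluminated aldimine, which is hydrolysed on neutral work-up so that the acid-sensitive allylic hydroxyl is not exposed to acid.

**Step 15**
Reactants: 23 {(2E,4E)-5-[(4R)-4-hydroxy-2,6,6-trimethylcyclohex-1-en-1-yl]-3-methylpenta-2,4-dien-1-yl}triphenylphosphonium bromide; 33 (2E,4E,6E)-2,7-dimethylocta-2,4,6-trienedial
Product: 35 (3R)-3-hydroxy-12'-apo-β-caroten-12'-al, via C15 ylide 34 (not isolated)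
Conditions: 33 (2.5 equiv, excess recovered), NaOMe (1.1 equiv), MeOH/CH2Cl2, −10 °C to rt; then reflux in EtOAc to equilibrate C11=C12 to E
Reagents that add atoms: (2E,4E,6E)-2,7-dimethylocta-2,4,6-trienedial (33), O=C/C(C)=C/C=C/C=C(C)/C=O
Why: Wittig olefination of the symmetrical dialdehyde used in excess to favour mono-condensation, the standard C15 + C10 union of carotenoid synthesis; the Z isomer at the new bond isomerises thermally to E.

**Step 16**
Reactants: 35 (3R)-3-hydroxy-12'-apo-β-caroten-12'-al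
Product: 36 (3R)-12'-apo-β-carotene-3,12'-diol
Conditions: NaBH4 (1 equiv), EtOH/THF, 0 °C
Reagents that add atoms: none
Why: chemoselective 1,2-reduction of the polyenal to the primary allylic alcohol by borohydride.

**Step 17**
Reactants: 36 (3R)-12'-apo-β-carotene-3,12'-diol; 22 triphenylphosphine hydrobromide
Product: 37 [(3R)-3-hydroxy-12'-apo-β-caroten-12'-yl]triphenylphosphonium bromide
Conditions: 22 (1.05 equiv), MeOH/CH2Cl2, rt, dark
Reagents that add atoms: triphenylphosphine hydrobromide (22), [Br-].c1ccc(cc1)[PH+](c1ccccc1)c1ccccc1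
Why: the same acid-mediated phosphonium salt formation as in step 10 (the retinol-to-retinylphosphonium type), with attack of the phosphine at the primary terminus of the polyenyl cation.

**Step 18**
Reactants: 37 [(3R)-3-hydroxy-12'-apo-β-caroten-12'-yl]triphenylphosphonium bromide; 32 (2E,4E)-5-[(1R,4R)-4-hydroxy-2,6,6-trimethylcyclohex-2-en-1-yl]-3-methylpenta-2,4-dienal
Product: 39 (3R,3'R,6'R)-β,ε-carotene-3,3'-diol, via C25 ylide 38 (not isolated)
Conditions: NaOMe (1.1 equiv), MeOH/CH2Cl2, 0 °C to rt; then reflux in heptane/EtOAc to equilibrate C11'=C12' to E; crystallisation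
Reagents that add atoms: aldehyde 32, O=C/C=C(C)/C=C/[C@H]1C(C)=C[C@H](O)CC1(C)C
Why: Wittig olefination of a polyenyl ylide with a dienal (the retinyl-ylide/retinal type) under basic, acid-free conditions that preserve the allylic 3'-hydroxyl and the C6' centre; the all-E isomer is reached by thermal isomerisation.

**Step 19**
Reactants: 39 (3R,3'R,6'R)-β,ε-carotene-3,3'-diol; 40 tetradecanoyl chloride
Product: 41 (3R,3'R,6'R)-β,ε-carotene-3,3'-diyl ditetradecanoate
Conditions: 40 (2.6 equiv), pyridine, DMAP (cat.), CH2Cl2, 0 °C to rt, dark, argon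
Reagents that add atoms: tetradecanoyl chloride (40), CCCCCCCCCCCCCC(Cl)=O
Why: DMAP-catalysed acylation of both secondary hydroxyls with retention at carbon; pyridine buffers the HCl so that the allylic 3'-oxygen does not ionise.

## Compound list

1 | 2-methylallylmagnesium chloride | CC(=C)C[Mg]Cl | starting material
2 | triethyl orthoformate | CCOC(OCC)OCC | starting material
3 | 4,4-diethoxy-2-methylbut-1-ene | CCOC(CC(C)=C)OCC | intermediate
4 | (2R,4R)-pentane-2,4-diol | C[C@@H](O)C[C@@H](C)O | starting material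
5 | (4R,6R)-4,6-dimethyl-2-(2-methylprop-2-en-1-yl)-1,3-dioxane | C=C(C)CC1O[C@H](C)C[C@@H](C)O1 | intermediate
6 | (Z)-but-2-ene-1,4-diyl diacetate | CC(=O)OC/C=C\COC(C)=O | starting material
7 | 4-[(4R,6R)-4,6-dimethyl-1,3-dioxan-2-yl]-3-methylbut-2-en-1-yl acetate (E/Z mixture, E expected to be major) | CC(=O)OCC=C(C)CC1O[C@H](C)C[C@@H](C)O1 | intermediate
8 | isobutylene (2-methylpropene) | CC(C)=C | starting material
9 | titanium tetrachloride | Cl[Ti](Cl)(Cl)Cl | starting material
10 | oxocarbenium titanate from ionisation of 7 | CC(=O)OCC=C(C)CC=[O+][C@H](C)C[C@@H](C)O[Ti-](Cl)(Cl)(Cl)Cl | intermediate (not isolated)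
11 | tertiary C1 cation after Prins addition of isobutylene | CC(=O)OCC=C(C)C[C@H](C[C+](C)C)O[C@H](C)C[C@@H](C)O[Ti-](Cl)(Cl)(Cl)Cl | intermediate (not isolated)
12 | cyclohexyl C5 cation after ring closure | CC(=O)OCC1[C+](C)C[C@@H](O[C@H](C)C[C@@H](C)O[Ti-](Cl)(Cl)(Cl)Cl)CC1(C)C | intermediate (not isolated)
13 | [(4S)-2-chloro-4-{[(2R,4R)-4-hydroxypentan-2-yl]oxy}-2,6,6-trimethylcyclohexyl]methyl acetate (epimers at ring C1/C2) | C[C@@H](O)C[C@@H](C)O[C@@H]1CC(C)(Cl)C(COC(C)=O)C(C)(C)C1 | intermediate
14 | [(4S)-2-chloro-2,6,6-trimethyl-4-{[(2R)-4-oxopentan-2-yl]oxy}cyclohexyl]methyl acetate (epimers at ring C1/C2) | CC(=O)C[C@@H](C)O[C@@H]1CC(C)(Cl)C(COC(C)=O)C(C)(C)C1 | intermediate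
15 | (1S)-3-chloro-4-(hydroxymethyl)-3,5,5-trimethylcyclohexan-1-ol (epimers at C3/C4) | O[C@@H]1CC(C)(Cl)C(CO)C(C)(C)C1 | intermediate
16 | (4S)-2-chloro-4-hydroxy-2,6,6-trimethylcyclohexane-1-carbaldehyde (epimers at C1/C2) | O[C@@H]1CC(C)(Cl)C(C=O)C(C)(C)C1 | intermediate (not isolated)
17 | (4R)-4-hydroxy-2,6,6-trimethylcyclohex-1-ene-1-carbaldehyde | O[C@@H]1CC(C)=C(C=O)C(C)(C)C1 | intermediate
18 | ethyl (2E)-4-(diethoxyphosphoryl)-3-methylbut-2-enoate | CCOC(=O)/C=C(C)/CP(=O)(OCC)OCC | starting material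
19 | sodium carbanion of 18 | [Na+].CCOC(=O)/C=C(C)/[CH-]P(=O)(OCC)OCC | intermediate (not isolated)
20 | ethyl (2E,4E)-5-[(4R)-4-hydroxy-2,6,6-trimethylcyclohex-1-en-1-yl]-3-methylpenta-2,4-dienoate | O[C@@H]1CC(C)=C(/C=C/C(C)=C/C(=O)OCC)C(C)(C)C1 | intermediate
21 | (2E,4E)-5-[(4R)-4-hydroxy-2,6,6-trimethylcyclohex-1-en-1-yl]-3-methylpenta-2,4-dien-1-ol | O[C@@H]1CC(C)=C(/C=C/C(C)=C/CO)C(C)(C)C1 | intermediate
22 | triphenylphosphine hydrobromide | [Br-].c1ccc(cc1)[PH+](c1ccccc1)c1ccccc1 | starting material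
23 | {(2E,4E)-5-[(4R)-4-hydroxy-2,6,6-trimethylcyclohex-1-en-1-yl]-3-methylpenta-2,4-dien-1-yl}triphenylphosphonium bromide | O[C@@H]1CC(C)=C(/C=C/C(C)=C/C[P+](c2ccccc2)(c2ccccc2)c2ccccc2)C(C)(C)C1.[Br-] | intermediate
24 | (R)-α-ionone, (3E)-4-[(1R)-2,6,6-trimethylcyclohex-2-en-1-yl]but-3-en-2-one | CC(=O)/C=C/[C@H]1C(C)=CCCC1(C)C | starting material
25 | diethyl (cyanomethyl)phosphonate | CCOP(=O)(CC#N)OCC | starting material
26 | sodium carbanion of 25 | [Na+].CCOP(=O)([CH-]C#N)OCC | intermediate (not isolated)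
27 | (2E,4E)-3-methyl-5-[(1R)-2,6,6-trimethylcyclohex-2-en-1-yl]penta-2,4-dienenitrile | N#C/C=C(C)/C=C/[C@H]1C(C)=CCCC1(C)C | intermediate
28 | tert-butyl hydroperoxide | CC(C)(C)OO | starting material
29 | (2E,4E)-3-methyl-5-[(1R)-2,6,6-trimethyl-4-oxocyclohex-2-en-1-yl]penta-2,4-dienenitrile | N#C/C=C(C)/C=C/[C@H]1C(C)=CC(=O)CC1(C)C | intermediate
30 | (2E,4E)-5-[(1R,4R)-4-hydroxy-2,6,6-trimethylcyclohex-2-en-1-yl]-3-methylpenta-2,4-dienenitrile | N#C/C=C(C)/C=C/[C@H]1C(C)=C[C@H](O)CC1(C)C | intermediate
31 | N,O-bis(diisobutylaluminium) aldimine from 30 | CC(C)C[Al](CC(C)C)N=C/C=C(C)/C=C/[C@H]1C(C)=C[C@H](O[Al](CC(C)C)CC(C)C)CC1(C)C | intermediate (not isolated)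
32 | (2E,4E)-5-[(1R,4R)-4-hydroxy-2,6,6-trimethylcyclohex-2-en-1-yl]-3-methylpenta-2,4-dienal | O=C/C=C(C)/C=C/[C@H]1C(C)=C[C@H](O)CC1(C)C | intermediate
33 | (2E,4E,6E)-2,7-dimethylocta-2,4,6-trienedial | O=C/C(C)=C/C=C/C=C(C)/C=O | starting material
34 | ylide of 23 | O[C@@H]1CC(C)=C(/C=C/C(C)=C/C=P(c2ccccc2)(c2ccccc2)c2ccccc2)C(C)(C)C1 | intermediate (not isolated)
35 | (3R)-3-hydroxy-12'-apo-β-caroten-12'-al | O[C@@H]1CC(C)=C(/C=C/C(C)=C/C=C/C(C)=C/C=C/C=C(C)/C=O)C(C)(C)C1 | intermediate
36 | (3R)-12'-apo-β-carotene-3,12'-diol | O[C@@H]1CC(C)=C(/C=C/C(C)=C/C=C/C(C)=C/C=C/C=C(C)/CO)C(C)(C)C1 | intermediate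
37 | [(3R)-3-hydroxy-12'-apo-β-caroten-12'-yl]triphenylphosphonium bromide | O[C@@H]1CC(C)=C(/C=C/C(C)=C/C=C/C(C)=C/C=C/C=C(C)/C[P+](c2ccccc2)(c2ccccc2)c2ccccc2)C(C)(C)C1.[Br-] | intermediate
38 | ylide of 37 | O[C@@H]1CC(C)=C(/C=C/C(C)=C/C=C/C(C)=C/C=C/C=C(C)/C=P(c2ccccc2)(c2ccccc2)c2ccccc2)C(C)(C)C1 | intermediate (not isolated)
39 | (3R,3'R,6'R)-β,ε-carotene-3,3'-diol (lutein) | O[C@@H]1CC(C)=C(/C=C/C(C)=C/C=C/C(C)=C/C=C/C=C(C)/C=C/C=C(C)/C=C/[C@H]2C(C)=C[C@H](O)CC2(C)C)C(C)(C)C1 | intermediate
40 | tetradecanoyl chloride (myristoyl chloride) | CCCCCCCCCCCCCC(Cl)=O | starting material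
41 | (3R,3'R,6'R)-β,ε-carotene-3,3'-diyl ditetradecanoate (lutein dimyristate) | CCCCCCCCCCCCCC(=O)O[C@@H]1CC(C)=C(/C=C/C(C)=C/C=C/C(C)=C/C=C/C=C(C)/C=C/C=C(C)/C=C/[C@H]2C(C)=C[C@H](OC(=O)CCCCCCCCCCCCC)CC2(C)C)C(C)(C)C1 | target

## Step count and risks

Total step count: 19. Longest linear sequence: 15 steps (steps 1–10, then 15–19); the ε-ring branch (steps 11–14) joins at step 18.

**Step 4 (carries the new method).** Cationic oligomerisation of isobutylene may outrun ring closure, or the weakly nucleophilic alkene may open the acetal through a looser ion pair and erode facial selectivity at C3. Fallback by known chemistry, with the two bonds made in two operations: setting out from 7, (2-methylallyl)trimethylsilane and TiCl4 in CH2Cl2 at −78 °C (Hosomi–Sakurai opening of the pentanediol acetal, an established and highly diastereoselective reaction of this acetal class) should give (5S)-5-{[(2R,4R)-4-hydroxypentan-2-yl]oxy}-3,7-dimethylocta-2,7-dien-1-yl acetate F1. Markovnikov protonation of its 1,1-disubstituted alkene with SnCl4/HCl in CH2Cl2 at −78 °C then starts an ordinary 1,5-diene cation–olefin monocyclisation (the geranyl acetate type) that ends in chloride capture, and the route is rejoined at 13.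

**Step 7.** The hindered primary hydroxyl may not be oxidised selectively beside the secondary one, or the γ-chloro alcohol may fragment under the basic conditions of step 6 before it is reached. Fallback that tells the two hydroxyls apart by protection instead of by reagent selectivity: setting out from 14, piperidinium acetate in warm benzene should effect the retro-Michael cleavage without touching the ester and give [(4S)-2-chloro-4-hydroxy-2,6,6-trimethylcyclohexyl]methyl acetate F2. Silylation (TBSCl, imidazole, DMF) gives [(4S)-4-{[tert-butyl(dimethyl)silyl]oxy}-2-chloro-2,6,6-trimethylcyclohexyl]methyl acetate F3, and brief methanolysis (K2CO3, MeOH, 0 °C) gives [(4S)-4-{[tert-butyl(dimethyl)silyl]oxy}-2-chloro-2,6,6-trimethylcyclohexyl]methanol F4. Dess–Martin oxidation gives (4S)-4-{[tert-butyl(dimethyl)silyl]oxy}-2-chloro-2,6,6-trimethylcyclohexane-1-carbaldehyde F5, and Et3N gives (4R)-4-{[tert-butyl(dimethyl)silyl]oxy}-2,6,6-trimethylcyclohex-1-ene-1-carbaldehyde F6. HF·pyridine in THF removes the silyl group and the route is rejoined at 17.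

**Step 13.** Facial selectivity in the ketone reduction may be poor, or catalyst and substrate preferences may oppose each other and favour the 3',6'-cis alcohol. Fallback that corrects the centre by inversion instead of by another hydride reagent: setting out from 29, Luche reduction (NaBH4, CeCl3·7H2O, MeOH, −20 °C) and separation should give (2E,4E)-5-[(1R,4S)-4-hydroxy-2,6,6-trimethylcyclohex-2-en-1-yl]-3-methylpenta-2,4-dienenitrile F7. Mitsunobu reaction with 4-nitrobenzoic acid (PPh3, diisopropyl azodicarboxylate, THF, 0 °C) inverts the carbinol centre to give (1R,4R)-4-[(1E,3E)-4-cyano-3-methylbuta-1,3-dien-1-yl]-3,5,5-trimethylcyclohex-2-en-1-yl 4-nitrobenzoate F8, and methanolysis (K2CO3, MeOH) returns the route at 30.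

## Further compounds

F1 | step 4 | (5S)-5-{[(2R,4R)-4-hydroxypentan-2-yl]oxy}-3,7-dimethylocta-2,7-dien-1-yl acetate | C[C@@H](O)C[C@@H](C)O[C@@H](CC(C)=C)CC(C)=CCOC(C)=O
F2 | step 7 | [(4S)-2-chloro-4-hydroxy-2,6,6-trimethylcyclohexyl]methyl acetate | O[C@@H]1CC(C)(Cl)C(COC(C)=O)C(C)(C)C1
F3 | step 7 | [(4S)-4-{[tert-butyl(dimethyl)silyl]oxy}-2-chloro-2,6,6-trimethylcyclohexyl]methyl acetate | CC(C)(C)[Si](C)(C)O[C@@H]1CC(C)(Cl)C(COC(C)=O)C(C)(C)C1
F4 | step 7 | [(4S)-4-{[tert-butyl(dimethyl)silyl]oxy}-2-chloro-2,6,6-trimethylcyclohexyl]methanol | CC(C)(C)[Si](C)(C)O[C@@H]1CC(C)(Cl)C(CO)C(C)(C)C1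
F5 | step 7 | (4S)-4-{[tert-butyl(dimethyl)silyl]oxy}-2-chloro-2,6,6-trimethylcyclohexane-1-carbaldehyde | CC(C)(C)[Si](C)(C)O[C@@H]1CC(C)(Cl)C(C=O)C(C)(C)C1
F6 | step 7 | (4R)-4-{[tert-butyl(dimethyl)silyl]oxy}-2,6,6-trimethylcyclohex-1-ene-1-carbaldehyde | CC(C)(C)[Si](C)(C)O[C@@H]1CC(C)=C(C=O)C(C)(C)C1
F7 | step 13 | (2E,4E)-5-[(1R,4S)-4-hydroxy-2,6,6-trimethylcyclohex-2-en-1-yl]-3-methylpenta-2,4-dienenitrile | N#C/C=C(C)/C=C/[C@H]1C(C)=C[C@@H](O)CC1(C)C
F8 | step 13 | (1R,4R)-4-[(1E,3E)-4-cyano-3-methylbuta-1,3-dien-1-yl]-3,5,5-trimethylcyclohex-2-en-1-yl 4-nitrobenzoate | N#C/C=C(C)/C=C/[C@H]1C(C)=C[C@H](OC(=O)c2ccc(cc2)[N+](=O)[O-])CC1(C)C
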